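Choosing the charge of free base comes first, so the earlier runs have to say what the electrophile costs in free base.

| flask | electrophile | free base | protonated nucleophile | remark | time |
|---|---|---|---|---|---|
| cedar | 0.80 M | 0.96 M | 1.04 M | run made earlier |  |
| birch | 0.80 M | 1.2 M | 1.04 M | run made earlier |  |
| maple | 0.80 M | 1.7 M | 1.04 M | run made earlier |  |
| noon | 0.80 M | 1.50 M | 1.04 M |  | 3.0 h |
| summer | 0.80 M | 0.880 M | 1.04 M |  | 3.0 h |
| spring | 0.80 M | 1.10 M | 1.04 M |  | 3.0 h |

- cedar (time / h: electrophile / %, target / %): 0.250: 36.5, 44.5; 0.500: 33.9, 33.9; 1.33: 24.3, 13.0; 3.00: 11.6, 2.0
- birch (time / h: electrophile / %, target / %): 0.833: 19.1, 26.2; 1.50: 15.6, 10.8; 2.50: 9.1, 5.2; 3.00: 9.3, 0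
- maple (time / h: electrophile / %, target / %): 0.250: 6.4, 70.9; 0.500: 3.0, 55.2; 1.33: 0, 18.2; 3.00: 0, 2.8

(standard deviation of a reading: 1 percentage point)

* part of the electrophile that has reacted at the end, noon
* part of the electrophile that has reacted at the end, summer
* part of the electrophile that has reacted at the end, spring
* what raising the concentration of free base from its lowest to its highest value here does to the part of the electrophile that has reacted (changes below 5 percentage points count as none) (it rises / no change / it falls)

The flasks share c(electrophile) and c(protonated nucleophile) but differ in c(free base), so that is the setting to follow. In cedar the electrophile already reads 36.5% at 0.250 h, but only 11.6% at 3.00 h: a burst, then a slow tail. Read as first order, that tail has a constant of 0.417 h⁻¹, and carried back to the start it puts the end of the burst at 40.5% left.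

Dividing the rate of loss of free base by that of electrophile drops time out and leaves a plain count, the base price: free base spent per electrophile in the burst, 2.02, a reading that takes the free base as spent in the burst. For birch this price gives 25.6% left after the burst, and birch's first reading, carried back with cedar's constant, gives 27.0%. Maple, with 1.7 M, holds more than the 1.61 M that its whole electrophile costs, and its electrophile reads 0% at 1.33 h.

So the burst's remainder, times the 28.6% that survives the tail, gives as my reckoning 98.0% reacted in noon, 87.0% in summer and 90.9% in spring.

The forecast, which holds that “the burst uses 2 base per electrophile”, gives 98% for noon, 86.5% for summer and 90.6% for spring, the last two slightly lower than my reckoning, and says of the part reacted, from the lowest c(free base) to the highest: it rises.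

The flasks give 97.2% in noon, 87.5% in summer and 90.0% in spring; of the part reacted, from the lowest c(free base) to the highest, the result is: it rises, by 9.7 percentage points.

    electrophile + nucleophile → acid set free + target (k = 0.0120 M⁻¹ s⁻¹)
    electrophile + acid set free → side product (k = 8.30 × 10⁻⁴ M⁻¹ s⁻¹)
    acid set free + free base ⇌ salt of the base, settled at all times (K = 15000 M⁻¹)
    target → over-reaction product (k = 3.80 × 10⁻⁴ s⁻¹)
    nucleophile + acid set free ⇌ protonated nucleophile, settled at all times (K = 1500 M⁻¹)

In summer the free base, the limiting reagent, stands at 0.0692% of its charge at 3.00 h; at the base price that charge pays for 54.5% of the electrophile, yet 87.5% has reacted. At that time in summer electrophile goes to target at half the rate of its loss to side product, and side product stands at 17.8%. The neighbour of summer charged with 0.26 M of protonated nucleophile has 0% of it left at 3.00 h and 32.6% of its electrophile reacted, which at the base price costs 0.525 M of free base; its salt of the base stands at 0.519 M.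

(The numbers in the tables come from a simulation with constants of no real substance; noise was put on by code.)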